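The readings stem from a simulated flask with made-up constants; noise was put on by code.

Watching the starting material misleads: in Saturday's run it is down to 3.0% at 0.667 min, yet target stands at 19.5%. The decision for the next run is whether west, at 30 °C with 0.85 mol% of second catalyst, needs heat to finish within 8.0 min.

| setting | Saturday's | west | east | south-west | north |
|---|---|---|---|---|---|
| starting material | 5.0 × 10⁻⁴ M | 5.0 × 10⁻⁴ M | 5.0 × 10⁻⁴ M | 5.0 × 10⁻⁴ M | 5.0 × 10⁻⁴ M |
| reagent | 0.80 equiv | 0.800 equiv | 0.800 equiv | 0.800 equiv | 0.800 equiv |
| free catalyst | 0.27 mol% | 0.27 mol% | 0.27 mol% | 0.27 mol% | 0.27 mol% |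
| second catalyst | 1.3 mol% | 0.85 mol% | 0.85 mol% | 0.85 mol% | 0.85 mol% |
| temperature | 30 °C | 30 °C | 55 °C | 5 °C | 80 °C |
| remark | run made earlier |  |  |  |  |
| time |  | 8.0 min | 8.0 min | 8.0 min | 8.0 min |

- Saturday's (time / min: target / %, starting material / %): 0.167: 2.8, 43.7; 0.333: 8.2, 18.4; 0.667: 19.5, 3.0; 1.00: 29.3, 0.8; 1.33: 37.3, 0.1; 2.00: 49.2, 0; 2.50: 56.2, 0.1

(scatter of a reading: 0.3 percentage points)

- what was read earlier has a scatter of 0.3 percentage points, one standard deviation
- the earlier runs do not show what temperature does; that part of a forecast is a guess
- no earlier run changes the charge of second catalyst; that part of a forecast is a guess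

* the best flask by amount of target, in percent of the starting material charged; "all alike" if 1.5 percentage points covers them all (west / east / south-west / north / all alike)
* amount of target at the end, in percent of the starting material charged, west
* amount of target at the end, in percent of the starting material charged, east
* amount of target at the end, in percent of the starting material charged, south-west
* amount of target at the end, in percent of the starting material charged, north

Early on, the starting material falls with a constant of 5.21 min⁻¹. With 0.80 equiv charged, reagent is the limiting reagent and caps target at 80.0% of the starting material. The approach of target to that cap reads as follows: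

slope = ln[(80.0% − 19.5%) / (80.0% − 56.2%)] / (2.50 min − 0.667 min) = 0.509 min⁻¹

Starting material falls ten times faster than this, so after the first minute the clock of the flask is the pseudo-first-order use of reagent. Assuming, as a guess, that the slope scales with second catalyst, the reckoning here carries the number of reagent lifetimes that a flask at 30 °C holds in its time:

n = 0.509 min⁻¹ × (0.85 mol% / 1.3 mol%) × 8.0 min = 2.66

room below the cap = 80.0% × exp(−n) = 5.6 percentage points

So this reckoning puts west at 74.4%. What temperature does is unmeasured, so the reckoning keeps west as the flask to run.

The forecast picks east, with west 73%, east 79%, south-west 25% and north 76%; east, it says, “reaches the 80% cap, with slight loss possible”.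

    starting material + free catalyst → free catalyst + open intermediate (k = 1.70 × 10⁵ M⁻¹ s⁻¹, Ea = 18.0 kJ mol⁻¹)
    second catalyst + open intermediate ⇌ catalyst intermediate (K = 39000 M⁻¹, k = 10000 M⁻¹ s⁻¹, Ea = 25.0 kJ mol⁻¹, ΔH = −12.0 kJ mol⁻¹)
    reagent + catalyst intermediate → second catalyst + target (k = 24000 M⁻¹ s⁻¹, Ea = 39.0 kJ mol⁻¹)
    reagent + target → over-reaction product (k = 110 M⁻¹ s⁻¹, Ea = 59.0 kJ mol⁻¹)
    (constants at 80 °C)

West gives 65.2%, east 56.0%, south-west 45.1% and north 44.5%, so west is the best flask. The step of reagent + target to over-reaction product speeds up 230 times from the coldest to the hottest flask, more than the 9.9 times of second catalyst + open intermediate, and north holds 17.7% of over-reaction product against 6.77% in west. West's 2.66 lifetimes leave 6.99% of the reagent charge in the reckoning, and west holds 1.56%. A neighbour of west with 2.1 mol% of second catalyst counts 6.58 lifetimes, and it ends with 0% of its reagent and target at 73.4%.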